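**Retrosynthetic overview**

- Ring labels: ring A is the phloroglucinol ring, ring C the dihydropyranone, ring B the aryl ring on C3, ring D the 2,2-dimethylpyran fused to ring B. The plan rests on the O1–C2–C3–C4 unit of ring C, a β-aryloxy ketone whose only stereocentre, C3, carries a hydrogen next to the C4 carbonyl and can therefore be created by face-selective protonation of the C3=C4 enol.
- Disconnection 1 (ring C, last bond): O1–C2, by catalytic enantioselective oxa-Michael closure with protonation at C3 of the open 2,4,6-trihydroxyphenyl 1-arylvinyl ketone.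
- Disconnection 2: C3–C4, by Ni/Cr-mediated addition of an alkenyl triflate (from the 6-acetylchromene) to persilylated phloroglucinaldehyde, then oxidation and desilylation with an acidic fluoride source.
- Disconnection 3 (ring D): chromene annulation of 2,4-dihydroxyacetophenone with 3-methylbut-2-enal.
- Ring order: rings A and B are bought, ring D is made first, ring C last.

Key step: step 8

Remark on the chemistry: the sense of induction of the new protonation cannot be taken from precedent. The squaramide pseudo-enantiomer in step 8 is the one that favours the product drawn. The configuration is to be assigned by electronic circular dichroism against a computed spectrum.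

**Route**

Step 1
Reactants: 1 (2,4-dihydroxyacetophenone); 2 (3-methylbut-2-enal)
Product: 3 1-(5-hydroxy-2,2-dimethyl-2H-chromen-6-yl)ethanone
Conditions: pyridine, 140 °C (sealed tube)
Reagents that add atoms: none
Why: Formal [3+3] chromene annulation (Knoevenagel-type condensation at the ring carbon between the two oxygens, then oxa-6π-electrocyclisation); the 2-hydroxyl stays hydrogen-bonded to the acetyl group, so the 4-oxygen closes ring D and the angular 5-hydroxy-6-acetyl pattern should result.

Step 2
Reactants: 3 (1-(5-hydroxy-2,2-dimethyl-2H-chromen-6-yl)ethanone)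
Product: 4 1-[5-(tert-butyldimethylsilyloxy)-2,2-dimethyl-2H-chromen-6-yl]ethanone
Conditions: TBSOTf, 2,6-lutidine, CH2Cl2, 0 °C
Reagents that add atoms: tert-butyldimethylsilyl trifluoromethanesulfonate, CC(C)(C)[Si](C)(C)OS(=O)(=O)C(F)(F)F
Why: O-silylation of a hindered, hydrogen-bonded phenol with a silyl triflate and a hindered pyridine base is standard and removes the one acidic proton before enolate formation.

Step 3
Reactants: 4 (1-[5-(tert-butyldimethylsilyloxy)-2,2-dimethyl-2H-chromen-6-yl]ethanone)
Product: 6 1-[5-(tert-butyldimethylsilyloxy)-2,2-dimethyl-2H-chromen-6-yl]ethenyl trifluoromethanesulfonate, via potassium enolate 5 (not isolated)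
Conditions: KN(SiMe3)2 (1.05 equiv), THF, −78 °C; then PhNTf2, −78 → −30 °C; chromatography on Et3N-deactivated silica
Reagents that add atoms: N-phenylbis(trifluoromethanesulfonimide), O=S(=O)(N(c1ccccc1)S(=O)(=O)C(F)(F)F)C(F)(F)F
Why: Enol triflate formation by kinetic deprotonation of the methyl ketone, its only enolisable position, and O-sulfonylation of the potassium enolate; a slight excess of base only and low temperature guard against elimination to the alkyne and silyl transfer between the oxygens.

Step 4
Reactants: 7 (2,4,6-trihydroxybenzaldehyde)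
Product: 8 2,4,6-tris(tert-butyldimethylsilyloxy)benzaldehyde
Conditions: TBSCl, imidazole, DMF, 23 → 40 °C
Reagents that add atoms: tert-butyldimethylsilyl chloride, CC(C)(C)[Si](C)(C)Cl
Why: Exhaustive silylation of the three phenols with silyl chloride and imidazole is routine and removes the acidic protons that would quench the organometallic partner of step 5.

Step 5
Reactants: 6 (alkenyl triflate); 8 (2,4,6-tris(tert-butyldimethylsilyloxy)benzaldehyde)
Product: 9 (RS)-2-[5-(tert-butyldimethylsilyloxy)-2,2-dimethyl-2H-chromen-6-yl]-1-[2,4,6-tris(tert-butyldimethylsilyloxy)phenyl]prop-2-en-1-ol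
Conditions: CrCl2 (4 equiv), NiCl2 (2 mol%), DMF–THF (3:1), 23 °C
Reagents that add atoms: none
Why: Nozaki–Hiyama–Kishi coupling, in which the nickel-activated alkenyl group is passed to chromium and adds chemoselectively to the aldehyde as a non-basic nucleophile that should not provoke silyl migration from the ortho oxygen; the carbinol centre forms racemic and is removed in step 6.

Step 6
Reactants: 9 (racemic allylic alcohol)
Product: 10 2-[5-(tert-butyldimethylsilyloxy)-2,2-dimethyl-2H-chromen-6-yl]-1-[2,4,6-tris(tert-butyldimethylsilyloxy)phenyl]prop-2-en-1-one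
Conditions: Dess–Martin periodinane, pyridine, CH2Cl2, 0 → 23 °C
Reagents that add atoms: none
Why: Dess–Martin oxidation of a secondary alcohol that is both benzylic and allylic is reliable under pyridine buffering and leaves the aryl silyl ethers and the chromene alkene untouched; the enone cannot close because every phenol is masked.

Step 7
Reactants: 10 (tetrakis-silylated enone)
Product: 11 2-(5-hydroxy-2,2-dimethyl-2H-chromen-6-yl)-1-(2,4,6-trihydroxyphenyl)prop-2-en-1-one
Conditions: HF·pyridine, THF, −20 → 0 °C; cold pH 5 phosphate work-up, concentration below 0 °C, used at once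
Reagents that add atoms: none
Why: Cleavage of aryl silyl ethers by an acidic fluoride source (Si–F bond formation) frees the four phenols without generating a phenoxide, so the hydroxy enone, whose known closure is base-mediated, should survive a cold, slightly acidic isolation.

Step 8
Reactants: 11 (2-(5-hydroxy-2,2-dimethyl-2H-chromen-6-yl)-1-(2,4,6-trihydroxyphenyl)prop-2-en-1-one)
Product: 13 (3R)-5,7-dihydroxy-3-(5-hydroxy-2,2-dimethyl-2H-chromen-6-yl)-2,3-dihydro-4H-chromen-4-one, via ring-closed enol 12 (not isolated)
Conditions: 3-{[3,5-bis(trifluoromethyl)phenyl]amino}-4-[(6′-methoxycinchonan-9-yl)amino]cyclobut-3-ene-1,2-dione (quinidine- or quinine-derived 9-epi squaramide, 10 mol%, pseudo-enantiomer giving 3R), MTBE–toluene (2:1), −40 °C, slow addition of 11 to the catalyst; cold filtration through acid-washed silica gel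
Reagents that add atoms: none
Why: Proposed new method: the quinuclidine nitrogen of the catalyst deprotonates the ring A hydroxyl that lies next to the vinyl group while the squaramide N–H bonds bind the ketone oxygen, the aryloxide adds to the terminal methylene carbon (intramolecular oxa-Michael addition), and the enolate form of 12, still held by the squaramide, takes its proton at C3 from the neighbouring quinuclidinium N–H. The closest known reaction type is the conjugate addition of thiols or nitrogen nucleophiles to α-substituted acrylic acid derivatives and enones with enantioselective protonation under bifunctional amine–thiourea or amine–squaramide catalysis, combined with the known racemic base-mediated closure of 2-hydroxyphenyl 1-arylvinyl ketones to isoflavanones. Ring C is closed by a 6-endo-trig attack of oxygen on C2, a stereoelectronically allowed mode, which forms the O1–C2 bond. C3, the only new stereocentre, is controlled by the catalyst alone, since proton delivery within the chiral ion pair reaches one face of the planar enolate. Site selectivity comes from the substrate: the two ortho hydroxyls of ring A are interchanged by rotation about the aryl–carbonyl bond, the para hydroxyl cannot reach the alkene, and the ring B hydroxyl could only close in a disfavoured 5-endo-trig mode. Enantioselectivity needs the catalysed proton transfer to outrun uncatalysed closure and later enolisation of 13, which slow addition of 11 to the catalyst at −40 °C, buffering of the quinuclidine by the acidic para hydroxyl of ring A in 11 and 13, and removal of the catalyst on cold acidic silica are meant to secure.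

**Compound list**

1 | 1-(2,4-dihydroxyphenyl)ethanone (2,4-dihydroxyacetophenone) | CC(=O)c1ccc(O)cc1O | starting material
2 | 3-methylbut-2-enal | CC(C)=CC=O | starting material
3 | 1-(5-hydroxy-2,2-dimethyl-2H-chromen-6-yl)ethanone | CC(=O)c1ccc2OC(C)(C)C=Cc2c1O | intermediate
4 | 1-[5-(tert-butyldimethylsilyloxy)-2,2-dimethyl-2H-chromen-6-yl]ethanone | CC(=O)c1ccc2OC(C)(C)C=Cc2c1O[Si](C)(C)C(C)(C)C | intermediate
5 | potassium 1-[5-(tert-butyldimethylsilyloxy)-2,2-dimethyl-2H-chromen-6-yl]ethenolate (not isolated) | [K+].C=C([O-])c1ccc2OC(C)(C)C=Cc2c1O[Si](C)(C)C(C)(C)C | intermediate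
6 | 1-[5-(tert-butyldimethylsilyloxy)-2,2-dimethyl-2H-chromen-6-yl]ethenyl trifluoromethanesulfonate | C=C(OS(=O)(=O)C(F)(F)F)c1ccc2OC(C)(C)C=Cc2c1O[Si](C)(C)C(C)(C)C | intermediate
7 | 2,4,6-trihydroxybenzaldehyde | O=Cc1c(O)cc(O)cc1O | starting material
8 | 2,4,6-tris(tert-butyldimethylsilyloxy)benzaldehyde | O=Cc1c(O[Si](C)(C)C(C)(C)C)cc(O[Si](C)(C)C(C)(C)C)cc1O[Si](C)(C)C(C)(C)C | intermediate
9 | (RS)-2-[5-(tert-butyldimethylsilyloxy)-2,2-dimethyl-2H-chromen-6-yl]-1-[2,4,6-tris(tert-butyldimethylsilyloxy)phenyl]prop-2-en-1-ol (racemic) | C=C(C(O)c1c(O[Si](C)(C)C(C)(C)C)cc(O[Si](C)(C)C(C)(C)C)cc1O[Si](C)(C)C(C)(C)C)c1ccc2OC(C)(C)C=Cc2c1O[Si](C)(C)C(C)(C)C | intermediate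
10 | 2-[5-(tert-butyldimethylsilyloxy)-2,2-dimethyl-2H-chromen-6-yl]-1-[2,4,6-tris(tert-butyldimethylsilyloxy)phenyl]prop-2-en-1-one | C=C(C(=O)c1c(O[Si](C)(C)C(C)(C)C)cc(O[Si](C)(C)C(C)(C)C)cc1O[Si](C)(C)C(C)(C)C)c1ccc2OC(C)(C)C=Cc2c1O[Si](C)(C)C(C)(C)C | intermediate
11 | 2-(5-hydroxy-2,2-dimethyl-2H-chromen-6-yl)-1-(2,4,6-trihydroxyphenyl)prop-2-en-1-one | C=C(C(=O)c1c(O)cc(O)cc1O)c1ccc2OC(C)(C)C=Cc2c1O | intermediate
12 | 3-(5-hydroxy-2,2-dimethyl-2H-chromen-6-yl)-2H-chromene-4,5,7-triol (ring-closed enol, catalyst-bound, not isolated) | CC1(C)C=Cc2c(ccc(C3=C(O)c4c(O)cc(O)cc4OC3)c2O)O1 | intermediate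
13 | (3R)-5,7-dihydroxy-3-(5-hydroxy-2,2-dimethyl-2H-chromen-6-yl)-2,3-dihydro-4H-chromen-4-one | CC1(C)C=Cc2c(ccc([C@@H]3COc4cc(O)cc(O)c4C3=O)c2O)O1 | target

**Step count**

Total: 8 steps. Longest linear sequence: 7 steps (steps 1, 2, 3, 5, 6, 7, 8); step 4 is the side branch.

**Steps most likely to fail**

Step 8. Facial selectivity of the proton transfer may be poor, because the enolate can also be protonated by the many free phenolic hydroxyls outside the catalyst pocket. Uncatalysed closure or slow enolisation of the product may erode what selectivity there is. The fallback sets out from 11 and comes back at 13. Compound 11 is closed with a catalytic amount of Et3N in ethyl acetate at 23 °C, the known base-mediated oxa-Michael closure of 2-hydroxyphenyl 1-arylvinyl ketones, to give the racemic isoflavanone F1. This is resolved by preparative HPLC on an amylose tris(3,5-dimethylphenylcarbamate) stationary phase, and the (3R) fraction is 13. The (3S)-enantiomer F2 is returned to F1 by brief exposure to Et3N in ethanol (enolisation at C3) and resolved again, so in principle no material is lost.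

Step 7. Ring closure may set in during the unmasking, through general-base catalysis by pyridine or fluoride once a ring A ortho oxygen is free. Cleavage of the hindered ring B silyl ether may also be too slow at low temperature. Either way, racemic material would enter step 8. The fallback sets out from 7 (and uses 6) and comes back at 11; it masks the ring A oxygens as acid-labile acetals so that the last unmasking needs only a weak acid. Compound 7 with 1-chloroethyl ethyl ether and NaH in DMF at 0 °C should give 2,4,6-tris(1-ethoxyethoxy)benzaldehyde F3, a mixture of diastereomers. Coupling with 6 under the conditions of step 5 gives the racemic allylic alcohol F4, and Dess–Martin oxidation gives the acetal-protected enone F5. Bu4NF buffered with acetic acid in THF at 0 °C removes the single ring B silyl group to give the ring B phenol F6. No closure can occur at this stage, because every ring A oxygen is still masked and the ring B oxygen could only close 5-endo. Pyridinium p-toluenesulfonate in methanol at 0 °C then exchanges the three acetals and sets 11 free in a medium that holds neither base nor fluoride.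

Step 5. Addition to the doubly ortho-substituted, electron-rich aldehyde may be slow, so that the alkenyl triflate is lost to reduction, homocoupling or hydrolysis back to 4. Silyl transfer from an ortho oxygen to the new alkoxide is a further possible loss. The fallback sets out from 6 and comes back at 9. The triflate is exchanged for iodide with NaI, catalytic Ni(OAc)2·4H2O, 1,5-cyclooctadiene and catalytic Zn in DMA–THF at 23 °C, a known nickel-catalysed halogenation of enol triflates, to give the alkenyl iodide F7. Iodine–magnesium exchange with i-PrMgCl·LiCl in THF at −20 °C gives the alkenylmagnesium chloride F8, a much stronger nucleophile than the chromium reagent. It is added to 8 at −40 °C and quenched cold with acetic acid to give 9. The carbon–magnesium bond is covalent enough that silyl migration from the ortho oxygen to carbon should stay slow at these temperatures.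

**Further compounds**

F1 | step 8 | rac-5,7-dihydroxy-3-(5-hydroxy-2,2-dimethyl-2H-chromen-6-yl)-2,3-dihydro-4H-chromen-4-one | CC1(C)C=Cc2c(ccc(C3COc4cc(O)cc(O)c4C3=O)c2O)O1
F2 | step 8 | (3S)-5,7-dihydroxy-3-(5-hydroxy-2,2-dimethyl-2H-chromen-6-yl)-2,3-dihydro-4H-chromen-4-one | CC1(C)C=Cc2c(ccc([C@H]3COc4cc(O)cc(O)c4C3=O)c2O)O1
F3 | step 7 | 2,4,6-tris(1-ethoxyethoxy)benzaldehyde (mixture of diastereomers) | O=Cc1c(OC(C)OCC)cc(OC(C)OCC)cc1OC(C)OCC
F4 | step 7 | 2-[5-(tert-butyldimethylsilyloxy)-2,2-dimethyl-2H-chromen-6-yl]-1-[2,4,6-tris(1-ethoxyethoxy)phenyl]prop-2-en-1-ol (mixture of stereoisomers) | C=C(C(O)c1c(OC(C)OCC)cc(OC(C)OCC)cc1OC(C)OCC)c1ccc2OC(C)(C)C=Cc2c1O[Si](C)(C)C(C)(C)C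
F5 | step 7 | 2-[5-(tert-butyldimethylsilyloxy)-2,2-dimethyl-2H-chromen-6-yl]-1-[2,4,6-tris(1-ethoxyethoxy)phenyl]prop-2-en-1-one | C=C(C(=O)c1c(OC(C)OCC)cc(OC(C)OCC)cc1OC(C)OCC)c1ccc2OC(C)(C)C=Cc2c1O[Si](C)(C)C(C)(C)C
F6 | step 7 | 2-(5-hydroxy-2,2-dimethyl-2H-chromen-6-yl)-1-[2,4,6-tris(1-ethoxyethoxy)phenyl]prop-2-en-1-one | C=C(C(=O)c1c(OC(C)OCC)cc(OC(C)OCC)cc1OC(C)OCC)c1ccc2OC(C)(C)C=Cc2c1O
F7 | step 5 | 5-(tert-butyldimethylsilyloxy)-6-(1-iodoethenyl)-2,2-dimethyl-2H-chromene | C=C(I)c1ccc2OC(C)(C)C=Cc2c1O[Si](C)(C)C(C)(C)C
F8 | step 5 | chlorido{1-[5-(tert-butyldimethylsilyloxy)-2,2-dimethyl-2H-chromen-6-yl]ethenyl}magnesium | C=C([Mg]Cl)c1ccc2OC(C)(C)C=Cc2c1O[Si](C)(C)C(C)(C)C
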